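## Analysis of the target

The target is a 2,5-diaryl-3,4-dimethyloxolane (tetrahydrofuran; O1, C2 to C5). C2 carries ring A (4-hydroxyphenyl). C5 carries ring B, a phenol whose hydroxyl is para to C5 and whose ortho position holds a (2R)-1-arylpropan-2-yl chain ending in ring C, a second 4-hydroxyphenyl group. The ring has four contiguous stereocentres, (2S,3S,4R,5R): the methyls on C3 and C4 are cis, each aryl is trans to its neighbouring methyl, and the two aryls are therefore cis. With identical aryl groups this core would be meso. Here the rings differ and a fifth stereocentre (R) sits four bonds from C5 across flat ring B, so the two senses of the core are diastereomers that differ only remotely. The sensitive groups are three free, oxidisable phenols and two para-hydroxybenzylic C–O bonds (O1–C2, O1–C5), which ionise under acid, open to quinone methides and are prone to hydrogenolysis. The molecule keeps no carbonyl or other handle, so the difficulty is the relative configuration of four adjacent ring carbons and its relation to the side-chain centre. The strategy rests on one feature: C3 and C4 are the β-carbons of two C6–C3 units joined tail to tail, and O1 bridges their benzylic carbons C2 and C5, each para to a phenol. The oxolane is thus the hydrate of a β–β-linked dimer of two 4-propenylphenols, one of which (ring B) already bears the third C6–C3 unit.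

## Retrosynthetic reasoning

**13 ⇒ 8 + 10 (through 12 and 11).** Target 13 is opened at O1–C2 and O1–C5, returning O1 to the aqueous medium, and at C3–C4. These are the bonds that can be cut without leaving a functional group behind. Each benzylic C–O bond is para to a phenol and is the formal product of a 1,6-addition to a quinone methide (12, then 11). The C3–C4 bond of bis-quinone methide 11 joins two carbons that each carry the spin of a propenyl-conjugated phenoxyl radical. Cutting C2–C3 or C4–C5 instead would require carbonyl or ester groups on C3 or C4 that must later be reduced to methyl. The gain is three bonds, the ring and all four ring stereocentres in one operation from two unprotected phenols, propenylphenol 8 and anol 10. The forward reaction needs β–β rather than β–ortho or β–O coupling, cross- rather than homo-coupling, the erythro pairing at C3–C4, and trans aryl–methyl relationships at C2–C3 and C4–C5. Only the last is under thermodynamic control, and the sense of the core relative to the side chain of 8 is not controlled at all. That is the price of a one-step, protecting-group-free endgame, so the rest of the route is kept short and conservative.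

**8 ⇒ 6 + 7.** The propenyl group is removed at the aryl–alkenyl bond, leaving bromobisphenol 6 and (E)-prop-1-enylboronic acid 7. A cross-coupling transfers the E geometry intact. Placing it last keeps the oxidation- and acid-sensitive propenylphenol out of every deprotection. It requires a bromide para to the ring B hydroxyl that survives all earlier steps.

**6 ⇒ 5.** Both phenols are masked as methyl ethers back to dimethyl ether 5. The building blocks are sold as methyl ethers, and these are inert to the coupling and hydrogenation steps. They can be removed with a strong Lewis acid because the molecule has no alkene at this stage.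

**5 ⇒ 4.** The side-chain stereocentre carries only an aryl, a methyl, a benzyl group and hydrogen, so no neighbouring group is available for an auxiliary or a directed reduction. It is traced to the C=C bond of (E)-α-methylstilbene 4 and set by a cationic iridium catalyst with a chiral P,N ligand, which needs no coordinating group. The forward reaction must add hydrogen to one face and leave the aryl bromide alone. E and Z isomers of such alkenes are reduced to opposite enantiomers, so 4 must be geometrically pure.

**4 ⇒ 2 + 3.** For that reason the alkene is cut at the bond between ring B and the methyl-bearing alkene carbon, not at the C=C bond. A carbonyl olefination on a hindered, ortho-substituted aryl ketone would give E/Z mixtures, whereas coupling of alkenylboronate 2 with 4-bromo-2-iodoanisole 3 is stereospecific. The coupling has to engage the iodide and spare the bromide.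

**2 ⇒ 1.** The boronate is traced to alkyne 1 by syn addition of H and B. The aryl group directs boron to the distal, methyl-bearing carbon, so the geometry and regiochemistry needed in 4 are both fixed here.

**10 ⇒ 9.** Anol 10 does not store well and is made when needed by cleaving the O–methyl bond of trans-anethole 9, which already has the E-propenyl group.

## Alternatives that were turned down

**Alternative 1:** Prins cyclisation with pinacol ring contraction.
- Disconnection: C4–C5 and, through a 1,2-shift, C2–C3.
- Key step: SnCl4 ionises an acetal precursor (a 4-alkenyl-1,3-dioxolane built from a ring B aldehyde and a ring A allylic diol) to an oxocarbenium ion. The trisubstituted alkene closes onto it (C5–C4). The tertiary cation at C3 triggers migration of C2, which contracts the six-membered ring and leaves a formyl group on C3, giving A1.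
- For: the chair-like cyclisation gives C2, C4, C5 and the quaternary C3 with predictable relative configuration. The absolute configuration comes from an enantiopure diol, so the relation of the core to the side-chain centre is set by design. On this point it is stronger than the chosen route, which leaves both the C3–C4 pairing and the sense of the core to separation.
- Against: the target has hydrogen on C3, so the formyl group of A1 must be excised from a quaternary, neopentyl position with retention (stoichiometric RhCl(PPh3)3 at high temperature). Three benzyl ethers must then be removed beside two benzylic C–O bonds. The diol needs its own asymmetric synthesis, and the ring B aldehyde needs the whole side-chain sequence used here plus a formylation.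
- Comparison: the step count would be well over twice that of the chosen route. The chosen route offers instead a coupling product that is the target itself, with no protecting group and nothing to delete.

**Alternative 2:** Carbene C–H insertion into a temporary dihydrobenzofuran.
- Disconnection: not in the oxolane, but the bond between the side-chain stereocentre and its CH2 group.
- Key step: Rh2(R-PTTL)4 turns a diazo ester precursor on ring B into a rhodium carbene that inserts into the benzylic C–H bond of an aryl benzyl ether, closing the cis-dihydrobenzofuran A2. The ring oxygen is the future ring B phenol, the ester the future methyl group, and the benzylic C–O bond is later cleaved reductively.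
- For: this class of insertion is reliably enantio- and cis-selective, the tether is the phenol oxygen itself, and the bromide of A2 is a handle for the rest.
- Against: the key step is spent on the stereocentre that is easiest to set, and the oxolane with its four centres is left entirely to later steps. A2 then needs ester-to-methyl reduction (three operations), a ring opening that spares the aryl bromide, and protecting-group changes. There is also a point of configuration: with C3 as drawn in A2, ester reduction and C2–O cleavage would give the (S) side chain, so the catalyst antipode or a deliberate epimerisation at C3 would be needed.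
- Comparison: about eight steps to reach the stage that compound 6 reaches in four here. Enantiocontrol at the side chain is equally good in principle; the chosen route gets it from one hydrogenation.

**Alternative 3:** Donor–acceptor cyclopropane plus aldehyde (3+2) annulation.
- Disconnection: O1–C5 and C2–C3.
- Key step: Sn(OTf)2 activates a ring B cyclopropane diester partner. The oxygen of a ring A aldehyde partner attacks the benzylic carbon with inversion, and the malonate carbon closes onto the aldehyde carbon, giving the 2,5-cis oxolane A3.
- For: convergent, stereospecific at C5 and reliably 2,5-cis. With an enantioenriched cyclopropane it fixes C2, C4 and C5 in the absolute sense, again better than the chosen route on the sense of the core.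
- Against: C3 emerges as a gem-diester. One ester must be lost and the other reduced to methyl. The configuration of C3 is then decided by a protonation between an aryl group on one face and a methyl group on the other, with no clear bias for the cis-dimethyl arrangement. The electron-rich, para-oxygenated donor also favours ring opening to a stabilised zwitterion, which erodes the stereospecificity, and the cyclopropane needs an asymmetric synthesis on the fully elaborated ring B.
- Comparison: roughly fifteen steps against seven, and the weak point of the chosen route (C3/C4) returns after many more steps.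

Key step: step 7

Assumption: the (S)-configured phosphinooxazoline ligand is taken to reduce alkene 4 with the facial sense known for the parent (E)-α-methylstilbene, which corresponds to (R)-5; the ligand antipode is used if the sense found is the opposite.

## Route

Step 1
Reactants: 1 1-methoxy-4-(prop-1-yn-1-yl)benzene
Product: 2 2-[(Z)-1-(4-methoxyphenyl)prop-1-en-2-yl]-4,4,5,5-tetramethyl-1,3,2-dioxaborolane
Conditions: B2pin2 (1.1 equiv), CuCl (5 mol %), P(p-tol)3 (6 mol %), NaOtBu (10 mol %), MeOH (2 equiv), THF, rt
Reagents that add atoms: bis(pinacolato)diboron, CC1(C)OB(OC1(C)C)B1OC(C)(C)C(C)(C)O1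
Why: Copper-catalysed formal hydroboration (borylcupration, then protonolysis of the alkenylcopper by MeOH). The Cu–B bond adds syn with copper on the aryl-bearing carbon, so boron ends on the methyl-bearing carbon cis to H, which fixes the alkene geometry for step 2.

Step 2
Reactants: 2 2-[(Z)-1-(4-methoxyphenyl)prop-1-en-2-yl]-4,4,5,5-tetramethyl-1,3,2-dioxaborolane; 3 4-bromo-2-iodo-1-methoxybenzene (4-bromo-2-iodoanisole)
Product: 4 4-bromo-1-methoxy-2-[(E)-1-(4-methoxyphenyl)prop-1-en-2-yl]benzene
Conditions: PdCl2(dppf) (3 mol %), K2CO3 (3 equiv), dioxane–H2O (5:1), 60 °C
Reagents that add atoms: none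
Why: Suzuki–Miyaura coupling with retention at the alkenyl carbon should give the (E)-α-methylstilbene as a single geometric isomer. Oxidative addition is much faster at C–I than at the C–Br bond para to the methoxy group, so the bromide is kept for step 5.

Step 3
Reactants: 4 4-bromo-1-methoxy-2-[(E)-1-(4-methoxyphenyl)prop-1-en-2-yl]benzene
Product: 5 4-bromo-1-methoxy-2-[(2R)-1-(4-methoxyphenyl)propan-2-yl]benzene
Conditions: [Ir(cod)(L)]BArF (2 mol %; L = (S)-4-tert-butyl-2-[2-(di-o-tolylphosphanyl)phenyl]-4,5-dihydrooxazole, BArF = B[3,5-(CF3)2C6H3]4), H2 (50 bar), CH2Cl2, rt
Reagents that add atoms: none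
Why: Asymmetric hydrogenation of an unfunctionalised trisubstituted alkene by a cationic iridium phosphinooxazoline catalyst, for which (E)-α-methylstilbenes are the standard substrate class. The chiral P,N pocket selects one enantioface and both hydrogens add syn, setting the side-chain stereocentre as (R); the aryl bromide and the ethers are inert to this catalyst.

Step 4
Reactants: 5 4-bromo-1-methoxy-2-[(2R)-1-(4-methoxyphenyl)propan-2-yl]benzene
Product: 6 4-bromo-2-[(2R)-1-(4-hydroxyphenyl)propan-2-yl]phenol
Conditions: BBr3 (3 equiv), CH2Cl2, −78 °C to rt; then H2O
Reagents that add atoms: none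
Why: Lewis-acid cleavage of aryl methyl ethers (bromide attacks the methyl group of the O–B adduct). It is done while the molecule has no alkene, and the stereocentre carries no ionisable or acidic bond, so it is not at risk.

Step 5
Reactants: 6 4-bromo-2-[(2R)-1-(4-hydroxyphenyl)propan-2-yl]phenol; 7 (E)-prop-1-enylboronic acid
Product: 8 2-[(2R)-1-(4-hydroxyphenyl)propan-2-yl]-4-[(E)-prop-1-enyl]phenol
Conditions: Pd(OAc)2 (3 mol %), SPhos (6 mol %), K3PO4 (4 equiv), dioxane–H2O (4:1), degassed, 80 °C; acidify to pH 5 under N2
Reagents that add atoms: none
Why: Suzuki–Miyaura coupling of an unprotected bromophenol with an alkenylboronic acid. The electron-rich biarylphosphine makes oxidative addition into the phenoxide-deactivated C–Br bond feasible, and the E geometry of 7 is transferred with retention; installing the propenyl group last means 8 never meets a deprotection reagent.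

Step 6
Reactants: 9 trans-anethole, 1-methoxy-4-[(E)-prop-1-enyl]benzene
Product: 10 anol, 4-[(E)-prop-1-enyl]phenol
Conditions: NaSEt (2.5 equiv), DMF, 140 °C; then dilute HCl; used at once
Reagents that add atoms: none
Why: SN2 demethylation of an aryl methyl ether by ethanethiolate in a dipolar aprotic solvent. The unactivated E-propenyl group is inert to the nucleophile and keeps its geometry.

Step 7
Reactants: 8 2-[(2R)-1-(4-hydroxyphenyl)propan-2-yl]-4-[(E)-prop-1-enyl]phenol; 10 anol (3 equiv)
Product: 13 (2S,3S,4R,5R)-2-(4-hydroxyphenyl)-5-{4-hydroxy-3-[(2R)-1-(4-hydroxyphenyl)propan-2-yl]phenyl}-3,4-dimethyloxolane (CNP0232576.1), via bis-quinone methide 11 (not isolated), via hydroxy quinone methide 12 (not isolated)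
Conditions: Ag2O (2 equiv based on 8, in portions), acetone–H2O (4:1), N2, dark, rt; filter (Celite), short SiO2 column to remove monomers; then TsOH·H2O (10 mol %), MeCN–H2O (9:1), rt; SiO2 chromatography, then preparative HPLC
Reagents that add atoms: water, O
Why: Ag2O removes one electron and one proton from each phenol; the phenoxyl radicals carry spin on the propenyl β-carbon, and β–β radical–radical coupling forms C3–C4 and gives bis-quinone methide 11. Water adds 1,6 to one quinone methide (12), and the new benzylic hydroxyl closes on the other by a 5-exo-trig oxa-1,6-addition that restores the second phenol and completes the oxolane (O1–C2 and O1–C5). The closest known reaction type is the oxidative β–β dimerisation of 4-propenylphenols in aqueous media to 2,5-diaryl-3,4-dimethyloxolanes, run here as a mixed coupling of two such phenols in the manner of dehydrogenative cross-coupling of monolignols. C3 and C4 are fixed in the radical coupling by the mutual approach of the two planar radicals, with no bias from either substrate; the erythro pairing needed here competes with the threo pairing, which a stacked approach of two E-configured radicals may well prefer, and the propenyl geometry is the only substrate variable that bears on it. C2 and C5 are set by the two oxygen additions anti to the neighbouring methyl groups, and because both C–O bonds are para-hydroxybenzylic they ionise reversibly under the catalytic acid of the second stage, so cis epimers should drain into the 2,3-trans/4,5-trans isomer, the most stable arrangement on a cis-dimethyl ring. The sense of the core relative to the remote (R) centre of 8 is uncontrolled, so 13 and its core diastereomer should form in similar amounts and are separated by preparative HPLC. Cross- over homo-coupling rests on the excess of the cheap partner 10; β–β over β–ortho and β–O coupling is helped only by the side chain blocking one ortho position of ring B, so 13 is expected as a minor component of the dimer fraction, and the oxidant is limited to one equivalent per phenol to spare the product phenols.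

## Compound list

1 | 1-methoxy-4-(prop-1-yn-1-yl)benzene | CC#Cc1ccc(OC)cc1 | starting material
2 | 2-[(Z)-1-(4-methoxyphenyl)prop-1-en-2-yl]-4,4,5,5-tetramethyl-1,3,2-dioxaborolane | COc1ccc(/C=C(\C)B2OC(C)(C)C(C)(C)O2)cc1 | intermediate
3 | 4-bromo-2-iodo-1-methoxybenzene | COc1ccc(Br)cc1I | starting material
4 | 4-bromo-1-methoxy-2-[(E)-1-(4-methoxyphenyl)prop-1-en-2-yl]benzene | COc1ccc(/C=C(\C)c2cc(Br)ccc2OC)cc1 | intermediate
5 | 4-bromo-1-methoxy-2-[(2R)-1-(4-methoxyphenyl)propan-2-yl]benzene | COc1ccc(C[C@@H](C)c2cc(Br)ccc2OC)cc1 | intermediate
6 | 4-bromo-2-[(2R)-1-(4-hydroxyphenyl)propan-2-yl]phenol | Oc1ccc(C[C@@H](C)c2cc(Br)ccc2O)cc1 | intermediate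
7 | (E)-prop-1-enylboronic acid | C/C=C/B(O)O | starting material
8 | 2-[(2R)-1-(4-hydroxyphenyl)propan-2-yl]-4-[(E)-prop-1-enyl]phenol | C/C=C/c1ccc(O)c([C@H](C)Cc2ccc(O)cc2)c1 | intermediate
9 | trans-anethole, 1-methoxy-4-[(E)-prop-1-enyl]benzene | COc1ccc(/C=C/C)cc1 | starting material
10 | anol, 4-[(E)-prop-1-enyl]phenol | C/C=C/c1ccc(O)cc1 | intermediate
11 | erythro β–β bis-para-quinone methide of 8 and 10 (new centres configured as C3 and C4 of 13; exocyclic geometry at ring B not defined) | C[C@@H](C=C1C=CC(=O)C([C@H](C)Cc2ccc(O)cc2)=C1)[C@H](C)C=C1C=CC(=O)C=C1 | intermediate
12 | hydroxy quinone methide, water adduct of 11 at the ring A methide carbon (addition at the ring B side first leads to the same product) | C[C@@H](C=C1C=CC(=O)C([C@H](C)Cc2ccc(O)cc2)=C1)[C@H](C)[C@H](O)c1ccc(O)cc1 | intermediate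
13 | (2S,3S,4R,5R)-2-(4-hydroxyphenyl)-5-{4-hydroxy-3-[(2R)-1-(4-hydroxyphenyl)propan-2-yl]phenyl}-3,4-dimethyloxolane | C[C@@H]1[C@H](C)[C@@H](c2ccc(O)cc2)O[C@H]1c1ccc(O)c([C@H](C)Cc2ccc(O)cc2)c1 | target

## Step count and least certain steps

Total step count: 7. Longest linear sequence: 6 (steps 1, 2, 3, 4, 5, 7); step 6 is a one-step side branch.

**Step 7 (key step).** Most likely to go wrong:
- coupling through the free ortho positions and the phenol oxygens may outrun β–β coupling;
- homo-dimerisation of each partner;
- the threo pairing may prevail at C3–C4;
- the two senses of the core are not discriminated and differ only remotely, so separation is hard;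
- the product phenols may be oxidised further.

Fallback (sets out from 6, returns at 13): the oxolane is built without oxidative coupling.
- Benzylation of 6 (BnBr, K2CO3, DMF) gives 1-(benzyloxy)-2-{(2R)-1-[4-(benzyloxy)phenyl]propan-2-yl}-4-bromobenzene F1.
- Bromine–lithium exchange (n-BuLi, THF, −78 °C) and acylation with N-methoxy-N-methylpropanamide give the propiophenone F2.
- Its lithium enolate (LiN(SiMe3)2, THF, −78 °C) is alkylated with commercial 1-[4-(benzyloxy)phenyl]-2-bromopropan-1-one F3 to the 2,3-dimethyl-1,4-diketone F4 (any diastereomer mixture).
- Paal–Knorr cyclodehydration (TsOH, toluene, reflux) gives the 2,5-diaryl-3,4-dimethylfuran F5.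
- Hydrogenation over Pd/C removes the three benzyl groups and adds hydrogen syn to one face of the furan, giving the all-cis oxolane triphenol F6 and so securing the cis-dimethyl relationship.
- Catalytic TsOH in wet MeCN then epimerises the para-hydroxybenzylic centres C2 and C5 to the trans arrangement, giving 13.

Both furan faces react, so the final separation of two core senses remains. Regiochemistry, cross-selectivity and the C3–C4 pairing no longer depend on a radical coupling, at the cost of four extra steps.

**Step 3.** Turnover may be slow or enantioselectivity eroded, because the ortho-methoxy group twists ring B out of conjugation and may bind the cationic iridium. Traces of geometric or regioisomeric alkene would also lower the enantiomeric purity. Fallback (sets out from 4, returns at 6): unselective hydrogenation with [Ir(cod)(PCy3)(py)]PF6 in CH2Cl2 gives racemic 4-bromo-1-methoxy-2-[1-(4-methoxyphenyl)propan-2-yl]benzene F7. BBr3 gives racemic 4-bromo-2-[1-(4-hydroxyphenyl)propan-2-yl]phenol F8, which is resolved by preparative chromatography on a polysaccharide chiral stationary phase to give 6.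

**Step 5.** Oxidative addition into the phenoxide-bearing aryl bromide may be sluggish, the boronic acid may protodeboronate, and the propenylphenol may oxidise or oligomerise in hot base. Fallback (sets out from 5, returns at 8): the coupling is run on the dimethyl ether, where it is routine, giving 1-methoxy-2-[(2R)-1-(4-methoxyphenyl)propan-2-yl]-4-[(E)-prop-1-enyl]benzene F9. Both methyl groups are then removed with NaSEt in DMF at 140 °C, as in step 6, to give 8.

**Step 2.** A second coupling at the bromide, or slow transmetallation of the hindered α-methyl alkenylboronate with protodeboronation, may lower the yield. Fallback (sets out from 3, returns at 4): selective iodine–magnesium exchange on 3 (iPrMgCl·LiCl, THF, −20 °C) and acylation with N-methoxy-N-methylacetamide give 1-(5-bromo-2-methoxyphenyl)ethan-1-one F10. Addition of 4-methoxybenzylmagnesium chloride gives the tertiary alcohol 2-(5-bromo-2-methoxyphenyl)-1-(4-methoxyphenyl)propan-2-ol F11. Acid dehydration (TsOH, toluene, reflux) gives 4 once the Z and 1,1-disubstituted isomers are removed by crystallisation or chromatography on AgNO3-impregnated silica. Geometric purity must be secured before step 3.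

## Further compounds

F1 | step 7 | 1-(benzyloxy)-2-{(2R)-1-[4-(benzyloxy)phenyl]propan-2-yl}-4-bromobenzene | C[C@H](Cc1ccc(OCc2ccccc2)cc1)c1cc(Br)ccc1OCc1ccccc1
F2 | step 7 | 1-{4-(benzyloxy)-3-[(2R)-1-(4-(benzyloxy)phenyl)propan-2-yl]phenyl}propan-1-one | CCC(=O)c1ccc(OCc2ccccc2)c([C@H](C)Cc2ccc(OCc3ccccc3)cc2)c1
F3 | step 7 | 1-[4-(benzyloxy)phenyl]-2-bromopropan-1-one (racemic) | CC(Br)C(=O)c1ccc(OCc2ccccc2)cc1
F4 | step 7 | 1-[4-(benzyloxy)phenyl]-4-{4-(benzyloxy)-3-[(2R)-1-(4-(benzyloxy)phenyl)propan-2-yl]phenyl}-2,3-dimethylbutane-1,4-dione (mixture at C2 and C3) | CC(C(=O)c1ccc(OCc2ccccc2)cc1)C(C)C(=O)c1ccc(OCc2ccccc2)c([C@H](C)Cc2ccc(OCc3ccccc3)cc2)c1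
F5 | step 7 | 2-[4-(benzyloxy)phenyl]-5-{4-(benzyloxy)-3-[(2R)-1-(4-(benzyloxy)phenyl)propan-2-yl]phenyl}-3,4-dimethylfuran | Cc1c(-c2ccc(OCc3ccccc3)cc2)oc(-c2ccc(OCc3ccccc3)c([C@H](C)Cc3ccc(OCc4ccccc4)cc3)c2)c1C
F6 | step 7 | all-cis (2R,3S,4R,5S)-2-(4-hydroxyphenyl)-5-{4-hydroxy-3-[(2R)-1-(4-hydroxyphenyl)propan-2-yl]phenyl}-3,4-dimethyloxolane (the face isomer that leads to 13; formed with its face diastereomer) | C[C@@H]1[C@H](C)[C@H](c2ccc(O)cc2)O[C@@H]1c1ccc(O)c([C@H](C)Cc2ccc(O)cc2)c1
F7 | step 3 | racemic 4-bromo-1-methoxy-2-[1-(4-methoxyphenyl)propan-2-yl]benzene | COc1ccc(CC(C)c2cc(Br)ccc2OC)cc1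
F8 | step 3 | racemic 4-bromo-2-[1-(4-hydroxyphenyl)propan-2-yl]phenol | Oc1ccc(CC(C)c2cc(Br)ccc2O)cc1
F9 | step 5 | 1-methoxy-2-[(2R)-1-(4-methoxyphenyl)propan-2-yl]-4-[(E)-prop-1-enyl]benzene | C/C=C/c1ccc(OC)c([C@H](C)Cc2ccc(OC)cc2)c1
F10 | step 2 | 1-(5-bromo-2-methoxyphenyl)ethan-1-one | CC(=O)c1cc(Br)ccc1OC
F11 | step 2 | 2-(5-bromo-2-methoxyphenyl)-1-(4-methoxyphenyl)propan-2-ol (racemic) | CC(O)(Cc1ccc(OC)cc1)c1cc(Br)ccc1OC
A1 | alternative 1 | 2-[4-(benzyloxy)phenyl]-5-{4-(benzyloxy)-3-[(2R)-1-(4-(benzyloxy)phenyl)propan-2-yl]phenyl}-3,4-dimethyloxolane-3-carbaldehyde (formyl on C3 cis to both aryl groups, methyls cis) | C[C@@H]1[C@](C=O)(C)[C@@H](c2ccc(OCc3ccccc3)cc2)O[C@H]1c1ccc(OCc2ccccc2)c([C@H](C)Cc2ccc(OCc3ccccc3)cc2)c1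
A2 | alternative 2 | methyl cis-2-[4-(benzyloxy)phenyl]-5-bromo-2,3-dihydro-1-benzofuran-3-carboxylate (2S,3R as drawn) | COC(=O)[C@H]1[C@@H](c2ccc(OCc3ccccc3)cc2)Oc2ccc(Br)cc21
A3 | alternative 3 | dimethyl 2-[4-(benzyloxy)phenyl]-5-{4-(benzyloxy)-3-[(2R)-1-(4-(benzyloxy)phenyl)propan-2-yl]phenyl}-4-methyloxolane-3,3-dicarboxylate (2,5-cis, 4,5-trans) | C[C@@H]1C(C(=O)OC)(C(=O)OC)[C@@H](c2ccc(OCc3ccccc3)cc2)O[C@H]1c1ccc(OCc2ccccc2)c([C@H](C)Cc2ccc(OCc3ccccc3)cc2)c1
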